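I take each product to use one partner, so I start by counting partner.

| flask | left-handed substrate | right-handed substrate | partner | remark | time |
|---|---|---|---|---|---|
| south-west | 0.0070 M | 0.0070 M | 0.020 M | run made earlier |  |
| north | 0.011 M | 0.011 M | 0.020 M | run made earlier |  |
| north-east | 0.0050 M | 0.0050 M | 0.030 M | run made earlier |  |
| flask | 0.0050 M | 0.0050 M | 0.0200 M |  | 4.0 min |

| run | time / min | left-handed product / % | right-handed product / % |
|---|---|---|---|
| south-west | 1.00 | 55.0 | 2.4 |
| south-west | 2.00 | 71.2 | 0.6 |
| south-west | 3.00 | 79.8 | 1.3 |
| south-west | 4.00 | 84.5 | 2.1 |
| north | 0.500 | 36.0 | 2.0 |
| north | 1.33 | 55.7 | 2.4 |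
| north | 2.50 | 68.4 | 1.3 |
| north | 4.00 | 71.1 | 0.9 |
| north-east | 0.333 | 39.6 | 0.2 |
| north-east | 0.667 | 60.1 | 2.3 |
| north-east | 1.50 | 80.0 | 1.8 |
| north-east | 4.00 | 96.7 | 1.7 |

(standard deviation of a reading: 1 percentage point)

- partner is single-handed; left-handed substrate and right-handed substrate are mirror images of each other, charged as a racemate, each of them at the stated concentration
- the numbers in the tables scatter by 1 percentage point (one standard deviation)
- an excess is below zero if the other one leads
- the handed part of partner does not stay in what it makes, so the products of the two hands are mirror images too

- left-handed product and right-handed product together, in percent of the left-handed substrate and right-handed substrate charged together, at 4.0 min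
- excess of left-handed product over right-handed product in the product at 4.0 min
- whether the exchange between left-handed substrate and right-handed substrate keeps pace with the reaction: how far the product's excess at 4.0 min gets from its value without exchange to its value with instant exchange (above 80% keeps pace, below 20% hardly takes part, else lags behind)

The north run is the place to count, because it is charged with more substrate than partner and its curve has nearly stopped: the two products together gain 2.3 percentage points between 2.50 min and 4.00 min. At 4.00 min those products leave 0.00416 M of the north run's partner unaccounted for. I call this share of the charge, f = 20.8%, the lost share. It is a reading, and it counts free partner along with partner gone elsewhere.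

Two amounts then matter for the flask: its charge of partner less the lost share, which I reckon is what product can draw on, 0.0158 M, and the two substrates together, 0.0100 M. The first is the greater, by a factor of 1.58, so I reckon that the substrates are the limiting reagent in the flask.

The forecast, noting that “exchange is clearly happening”, gives a yield of 92%, an excess of 96%, and for the exchange: keeps pace.

The flask gives a yield of 91.1% and an excess of 95.0%, and the exchange keeps pace, getting 94% of the way.

    partner + left-handed substrate → left-handed product (k = 3.33 M⁻¹ s⁻¹)
    partner + right-handed substrate → right-handed product (k = 0.0653 M⁻¹ s⁻¹)
    left-handed substrate ⇌ achiral form (K = 0.309, k = 0.108 s⁻¹)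
    right-handed substrate ⇌ achiral form (K = 0.309, k = 0.108 s⁻¹)
    partner → decomposition product (k = 9.32 × 10⁻⁵ s⁻¹)
    partner → decomposed reagent (k = 0.00262 s⁻¹)
    partner ⇌ dormant form (K = 0.290, k = 0.0631 s⁻¹)

At 4.00 min the flask holds 0.00584 M of partner, free and dormant, against 8.88 × 10⁻⁴ M of the two substrates and the achiral form together, the order I reckoned. A neighbouring flask, like this one but charged with 0.080 M of partner, gets the same reckoning: less the lost share, I count 0.0634 M of partner for product, 6.34 times the substrates. At 4.00 min that flask has 41% of its charged partner and 0.013% of its charged left-handed substrate still unbound, so the order holds again. Its yield is >99.9%, but its right-handed product stands at 4.84% and its excess at 90.3%.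

All runs stem from a simulated flask with constants of no real substance; the scatter is artificial.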